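Ring B is cut at its two bonds to the arene: the aryl ether O–C(aryl) bond on the C2 oxygen and the aryl–C7' bond. Because C2–O and C7' sit cis-1,3 on cyclopentane ring C, removing the arene leaves a bridged lactol (2-oxabicyclo[2.2.1]heptane) of a C2 alcohol and a C4 aldehyde. In one operation, the ring-opened C2 alkoxide adds to 3,5-bis(methoxymethoxy)benzyne and the resulting aryl anion closes onto the C7' aldehyde, inserting ring A into the O–C7' bond and forming oxepane ring B. The lactol, carrying rings C, D and E with C4, C5, C6 and C7 set, comes from (+)-2-carene by an intramolecular ynone Diels–Alder reaction and an epoxide ring contraction.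

Key step: step 16

Remarks on the chemistry:
- Atom labels (terpene part): C10 (bears CH3) and C1 are the ring D alkene carbons of the target, C2 the O-bearing CH, C3 the CH2 of ring C, C4 the quaternary carbon, C5 the ring-fusion CH, C6 and C7 the cyclopropane CH carbons, C8 and C9 the ring D CH2 groups, C11 the CMe2 carbon, C7' the carbon on C4 that ends as the benzylic CH (in 9–11 it is still a ring carbon). Rings: A arene, B oxepane, C cyclopentane, D seven-membered carbocycle, E cyclopropane.
- Assumption: C10 of 14, the anomeric carbon of 15 and the C7' carbinol of 24 are drawn as single epimers although mixtures may form; none of these centres survives unchanged into the target.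

Step 1
Reactants: 1 (+)-2-carene
Product: 3 keto acetal 4-[(1R,3S)-3-(dimethoxymethyl)-2,2-dimethylcyclopropyl]butan-2-one, via keto aldehyde 2 (not isolated)
Conditions: O3, CH2Cl2/MeOH, −78 °C; Me2S, −78 °C to rt; then HC(OMe)3, PPTS (cat.), rt
Reagents that add atoms: ozone O=[O+][O-]; trimethyl orthoformate COC(OC)OC
Why: Ozonolysis with reductive work-up cleaves only the trisubstituted alkene and leaves both cyclopropane stereocentres untouched, after which acid-catalysed acetalisation with the orthoformate masks the aldehyde far faster than the methyl ketone.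

Step 2
Reactants: 3 keto acetal
Product: 4 acid 3-[(1R,3S)-3-(dimethoxymethyl)-2,2-dimethylcyclopropyl]propanoic acid
Conditions: Br2, NaOH, H2O/1,4-dioxane, 0 °C; then cold 1 M HCl to pH 4
Reagents that add atoms: sodium hydroxide [Na+].[OH-]
Why: Haloform reaction: the methyl ketone is tribrominated and cleaved by hydroxide, which removes the carene methyl as bromoform and leaves C10 as a carboxylic acid, while acetal and cyclopropane tolerate cold alkaline hypobromite.

Step 3
Reactants: 4 acid
Product: 6 aldehyde Weinreb amide 3-[(1R,3S)-3-formyl-2,2-dimethylcyclopropyl]-N-methoxy-N-methylpropanamide, via acetal Weinreb amide 5 (not isolated)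
Conditions: MeNHOMe·HCl, EDC·HCl, i-Pr2NEt, DMAP (cat.), CH2Cl2, rt; then 1 M HCl, THF, rt
Reagents that add atoms: N,O-dimethylhydroxylamine hydrochloride CNOC.Cl; water O
Why: Carbodiimide amide coupling gives the Weinreb amide and mild aqueous acid then hydrolyses the dimethyl acetal, conditions under which the amide and the cis-cyclopropane persist.

Step 4
Reactants: 6 aldehyde Weinreb amide
Product: 7 (E)-enal N-methoxy-N-methyl-3-[(1R,3S)-2,2-dimethyl-3-[(E)-2-methyl-3-oxoprop-1-enyl]cyclopropyl]propanamide
Conditions: Ph3P=C(CH3)CHO, toluene, 80 °C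
Reagents that add atoms: 2-(triphenylphosphoranylidene)propanal CC(C=O)=P(c1ccccc1)(c1ccccc1)c1ccccc1
Why: Wittig olefination with a stabilised ylide reacts only with the aldehyde and gives the (E)-2-methyl enal, the geometry the later diene needs.

Step 5
Reactants: 7 (E)-enal
Product: 8 diene Weinreb amide N-methoxy-N-methyl-3-[(1R,3S)-2,2-dimethyl-3-[(1E)-2-methylbuta-1,3-dienyl]cyclopropyl]propanamide
Conditions: MePPh3Br, KOt-Bu, THF, 0 °C; add 7, −78 to 0 °C
Reagents that add atoms: methyltriphenylphosphonium bromide C[P+](c1ccccc1)(c1ccccc1)c1ccccc1.[Br-]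
Why: Wittig methylenation adds to the enal carbonyl in 1,2 fashion at low temperature and spares the Weinreb amide, giving the (E)-1-substituted 2-methylbuta-1,3-diene.

Step 6
Reactants: 8 diene Weinreb amide
Product: 9 dienyl ynone 5-[(1R,3S)-2,2-dimethyl-3-[(1E)-2-methylbuta-1,3-dienyl]cyclopropyl]pent-1-yn-3-one
Conditions: HC≡CMgBr, THF, 0 °C; inverse quench into cold 1 M HCl
Reagents that add atoms: ethynylmagnesium bromide C#C[Mg]Br
Why: Weinreb ketone synthesis: the chelated tetrahedral magnesium adduct prevents over-addition, and inverse acidic quench releases the terminal ynone while protonating the liberated amine so that it cannot add to the ynone.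

Step 7
Reactants: 9 dienyl ynone
Product: 10 tricyclic dienone (C10 ketone; C1=C2 and C4=C7' in a cyclohexa-1,4-diene; rings D and E cis-fused; 5-H trans to 6-H)
Conditions: toluene (0.01 M), BHT (cat.), 90 °C, degassed
Reagents that add atoms: none
Why: Intramolecular Diels–Alder reaction (ynone dienophile, five-atom tether preorganised by the cis-cyclopropane): the ynone reaches diene terminus C5 from the side of its own tether while the vinylcyclopropane keeps its s-trans bisected conformation with 5-H under the CMe2 bridge, so ring D and the cyclohexa-1,4-diene form together and C5 is set with 5-H trans to 6-H.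

Step 8
Reactants: 10 tricyclic dienone
Product: 11 epoxy enone (C4–C7' epoxide on the face of 5-H)
Conditions: mCPBA, NaHCO3, CH2Cl2, 0 °C
Reagents that add atoms: mCPBA OOC(=O)c1cccc(Cl)c1
Why: Prilezhaev epoxidation selects the electron-rich trisubstituted C4=C7' alkene over the electron-poor enone alkene and should occur on the face of 5-H, anti to the C5–C6 bond and ring D, which sets C4 and C7' of the epoxide.

Step 9
Reactants: 11 epoxy enone
Product: 12 keto aldehyde (ring C cyclopentene C1=C2; quaternary C4 with CH3 and CHO; CHO syn to 5-H)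
Conditions: MeAl(OC6H2-4-Br-2,6-t-Bu2)2 (2.2 equiv, preformed), CH2Cl2, −78 °C
Reagents that add atoms: none
Why: Meinwald rearrangement (semipinacol ring contraction): the bulky aluminium Lewis acid opens the epoxide at tertiary C4 and ring bond C3–C7' migrates to C4 anti to the departing oxygen in preference to hydride, which contracts the six-membered ring to ring C and fixes quaternary C4 with the formyl group syn to 5-H.

Step 10
Reactants: 12 keto aldehyde
Product: 13 keto dimethyl acetal (C7' as CH(OMe)2)
Conditions: HC(OMe)3, MeOH, CSA (cat.), rt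
Reagents that add atoms: trimethyl orthoformate COC(OC)OC
Why: Acid-catalysed acetalisation with trimethyl orthoformate protects the aldehyde, the conjugated cycloheptenone being much less electrophilic, so that the carbonyls are differentiated for the methyl addition.

Step 11
Reactants: 13 keto dimethyl acetal
Product: 14 tertiary allylic alcohol (C10 carbinol with CH3; C1=C2 retained)
Conditions: MeLi, CeCl3, THF, −78 °C; H2O quench
Reagents that add atoms: methyllithium [Li]C
Why: 1,2-Addition of the non-basic organocerium reagent to the enone carbonyl introduces the C10 methyl without enolisation or conjugate addition, and the configuration of the new carbinol does not matter because C10 becomes sp2 in step 12.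

Step 12
Reactants: 14 tertiary allylic alcohol
Product: 15 bridged lactol (C2–O–C7'(OH) bridge across ring C; tetrasubstituted C1=C10 alkene)
Conditions: p-TsOH·H2O (cat.), THF/H2O (4:1), rt to 40 °C
Reagents that add atoms: water O
Why: SN1 allylic transposition with intramolecular oxygen capture: acid ionises the tertiary allylic alcohol to the C10–C1–C2 allyl cation and unmasks the aldehyde, whose hydrate is held over one face of ring C by C4 and closes on C2 (5-exo), which sets C2–O cis to C7' and leaves the tetrasubstituted C1=C10 alkene.

Step 13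
Reactants: 16 phloroglucinol
Product: 17 3,5-bis(methoxymethoxy)phenol
Conditions: MOMCl (2.1 equiv), i-Pr2NEt, THF/CH2Cl2, 0 °C to rt
Reagents that add atoms: chloromethyl methyl ether COCCl
Why: Williamson-type O-alkylation of the symmetric triol with two equivalents of MOMCl gives the bis-ether, which has only one constitution and is separated from mono- and tris-ether.

Step 14
Reactants: 17 3,5-bis(methoxymethoxy)phenol
Product: 18 2-bromo-3,5-bis(methoxymethoxy)phenol
Conditions: NBS, i-Pr2NH (cat.), CH2Cl2, −78 °C
Reagents that add atoms: N-bromosuccinimide O=C1CCC(=O)N1Br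
Why: Electrophilic aromatic bromination under amine catalysis is ortho-selective for phenols, and the two ortho positions are equivalent, so bromine enters between OH and one OMOM group.

Step 15
Reactants: 18 2-bromo-3,5-bis(methoxymethoxy)phenol
Product: 21 3,5-bis(methoxymethoxy)-2-(trimethylsilyl)phenyl triflate, via aryl silyl ether 19 (not isolated), via ortho-silyl phenoxide 20 (not isolated)
Conditions: (Me3Si)2NH, THF, 65 °C, evaporate; n-BuLi, THF, −100 to −78 °C; Tf2O, −100 to −78 °C
Reagents that add atoms: hexamethyldisilazane C[Si](C)(C)N[Si](C)(C)C; triflic anhydride O=S(=O)(OS(=O)(=O)C(F)(F)F)C(F)(F)F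
Why: O-Silylation followed by bromine–lithium exchange triggers the retro-Brook (anionic 1,3 O-to-C silyl) migration, and the resulting lithium phenoxide is triflated to give the ortho-silylaryl triflate.

Step 16
Reactants: 15 bridged lactol; 21 3,5-bis(methoxymethoxy)-2-(trimethylsilyl)phenyl triflate
Product: 24 ring B benzylic alcohol (arene between the C2 oxygen and C7'; 7'-OH syn to the C4 methyl; two MOM ethers), via aryne 22 (not isolated), via open hydroxy aldehyde 23 (not isolated)
Conditions: CsF (4 equiv), THF, 60 °C, 21 (1.5 equiv) added slowly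
Reagents that add atoms: none
Why: Proposed new method: fluoride releases aryne 22 from 21, and the cesium alkoxide of the ring-opened tautomer 23 (in ring–chain equilibrium with the strained bridged lactolate, whose neopentyl hemiacetal oxygen is the poorer nucleophile) adds through the C2 oxygen to the aryne carbon meta to the 3-OMOM group, giving an aryl anion flanked by OMOM and the new ether oxygen that attacks the C4 aldehyde; the closest known chemistry is the aryne annulation of salicylaldehydes and salicylates (xanthene and xanthone syntheses) and alkoxide addition to 3-alkoxyarynes with carbonyl capture, extended here to an aliphatic lactol and a seven-membered ring. Ring B closes 7-exo-trig, and the step forms both the O–aryl and the aryl–C7' bond. The C7' carbinol is the only new stereocentre; the aldehyde on the cis-bridged ring C should turn its oxygen toward the C4 methyl and away from ring D as drawn, but either epimer is acceptable because step 17 passes through the planar benzylic cation. The step needs aryne regioselectivity, secured by the inductive bias of the 3-alkoxy group, and cyclisation before protonation of the aryl anion, favoured by the aprotic ether solvent, excess CsF and the cis disposition of the C2 oxygen and the aldehyde that the lactol guarantees.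

Step 17
Reactants: 24 ring B benzylic alcohol; 25 methallyltrimethylsilane
Product: 26 7'-methallyl compound (2-methylallyl on C7' syn to the C4 methyl)
Conditions: BF3·OEt2, CH2Cl2, −78 °C
Reagents that add atoms: none
Why: Hosomi–Sakurai-type SN1 allylation: BF3 ionises the benzylic alcohol to a cation stabilised by three ring oxygens, and the allylsilane attacks from the face of the C4 methyl because the C1–C5 bridge with ring D covers the other face, which sets C7' irrespective of the carbinol configuration.

Step 18
Reactants: 26 7'-methallyl compound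
Product: 27 7'-isobutyl bis-MOM ether
Conditions: H2 (1 atm), RhCl(PPh3)3 (10 mol%), toluene/EtOH, rt
Reagents that add atoms: none
Why: Homogeneous hydrogenation with RhCl(PPh3)3 saturates the unhindered 1,1-disubstituted alkene, whereas the tetrasubstituted C1=C10 alkene, the cyclopropane and the aryl ethers are inert to this catalyst.

Step 19
Reactants: 27 7'-isobutyl bis-MOM ether
Product: 28 7'-isobutyl diphenol
Conditions: p-TsOH·H2O (cat.), MeOH, 40 °C
Reagents that add atoms: none
Why: Acid-catalysed acetal exchange with methanol cleaves both aryl MOM ethers as dimethoxymethane under conditions mild enough to spare the allylic aryl ether, the alkene and the cyclopropane.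

Step 20
Reactants: 28 7'-isobutyl diphenol
Product: 30 target CNP0388405.1, via bis-iminium salt 29 (not isolated)
Conditions: POCl3, DMF, 0 to 40 °C; then H2O, rt
Reagents that add atoms: N,N-dimethylformamide CN(C)C=O; water O
Why: Double Vilsmeier–Haack formylation: both free positions of the ring are ortho or para to three oxygen substituents, so the chloroiminium ion substitutes twice, and hydrolysis of the bis-iminium salt liberates the two aldehydes.

Compound list
1 | (+)-2-carene, (1S,6R)-3,7,7-trimethylbicyclo[4.1.0]hept-2-ene | CC1=C[C@H]2[C@@H](CC1)C2(C)C | starting material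
2 | keto aldehyde, (1S,3R)-2,2-dimethyl-3-(3-oxobutyl)cyclopropane-1-carbaldehyde (cis; not isolated) | O=C[C@H]1[C@@H](CCC(C)=O)C1(C)C | intermediate
3 | keto acetal, 4-[(1R,3S)-3-(dimethoxymethyl)-2,2-dimethylcyclopropyl]butan-2-one | COC(OC)[C@H]1[C@@H](CCC(C)=O)C1(C)C | intermediate
4 | acid, 3-[(1R,3S)-3-(dimethoxymethyl)-2,2-dimethylcyclopropyl]propanoic acid | COC(OC)[C@H]1[C@@H](CCC(=O)O)C1(C)C | intermediate
5 | acetal Weinreb amide, 3-[(1R,3S)-3-(dimethoxymethyl)-2,2-dimethylcyclopropyl]-N-methoxy-N-methylpropanamide (not isolated) | COC(OC)[C@H]1[C@@H](CCC(=O)N(C)OC)C1(C)C | intermediate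
6 | aldehyde Weinreb amide, 3-[(1R,3S)-3-formyl-2,2-dimethylcyclopropyl]-N-methoxy-N-methylpropanamide | O=C[C@H]1[C@@H](CCC(=O)N(C)OC)C1(C)C | intermediate
7 | (E)-enal, N-methoxy-N-methyl-3-[(1R,3S)-2,2-dimethyl-3-[(E)-2-methyl-3-oxoprop-1-enyl]cyclopropyl]propanamide | O=C/C(C)=C/[C@H]1[C@@H](CCC(=O)N(C)OC)C1(C)C | intermediate
8 | diene Weinreb amide, N-methoxy-N-methyl-3-[(1R,3S)-2,2-dimethyl-3-[(1E)-2-methylbuta-1,3-dienyl]cyclopropyl]propanamide | C=C/C(C)=C/[C@H]1[C@@H](CCC(=O)N(C)OC)C1(C)C | intermediate
9 | dienyl ynone, 5-[(1R,3S)-2,2-dimethyl-3-[(1E)-2-methylbuta-1,3-dienyl]cyclopropyl]pent-1-yn-3-one | C=C/C(C)=C/[C@H]1[C@@H](CCC(=O)C#C)C1(C)C | intermediate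
10 | tricyclic dienone: ring D ketone at C10 conjugated with C1=C2, cyclohexa-1,4-diene with C4(CH3)=C7', rings D and E cis-fused, 5-H trans to 6-H | O=C1C2=CCC=C(C)[C@H]2[C@H]2[C@@H](CC1)C2(C)C | intermediate
11 | epoxy enone: 10 with a C4–C7' epoxide on the face of 5-H | O=C1C2=CC[C@@H]3O[C@]3(C)[C@H]2[C@H]2[C@@H](CC1)C2(C)C | intermediate
12 | keto aldehyde: cyclopentene ring C (C1=C2), quaternary C4 with CH3 and CHO, CHO syn to 5-H | O=C1C2=CC[C@](C)(C=O)[C@H]2[C@H]2[C@@H](CC1)C2(C)C | intermediate
13 | keto dimethyl acetal of 12 | O=C1C2=CC[C@](C)(C(OC)OC)[C@H]2[C@H]2[C@@H](CC1)C2(C)C | intermediate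
14 | tertiary allylic alcohol: C10(OH)CH3 adduct of 13, C10 configuration open | CC1(O)C2=CC[C@](C)(C(OC)OC)[C@H]2[C@H]2[C@@H](CC1)C2(C)C | intermediate
15 | bridged terpene lactol: C2–O–C7'(OH) across ring C, C1=C10 alkene, 5-H, C2–O and C7' on one face of ring C | CC1=C2[C@H]([C@H]3[C@@H](CC1)C3(C)C)[C@]1(C)C[C@H]2O[C@H]1O | intermediate
16 | phloroglucinol | Oc1cc(O)cc(O)c1 | starting material
17 | 3,5-bis(methoxymethoxy)phenol | COCOc1cc(O)cc(OCOC)c1 | intermediate
18 | 2-bromo-3,5-bis(methoxymethoxy)phenol | Oc1cc(OCOC)cc(OCOC)c1Br | intermediate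
19 | [2-bromo-3,5-bis(methoxymethoxy)phenoxy]trimethylsilane (not isolated) | C[Si](C)(C)Oc1cc(OCOC)cc(OCOC)c1Br | intermediate
20 | 3,5-bis(methoxymethoxy)-2-(trimethylsilyl)phenol, present as its lithium salt (not isolated) | C[Si](C)(C)c1c(O)cc(OCOC)cc1OCOC | intermediate
21 | 3,5-bis(methoxymethoxy)-2-(trimethylsilyl)phenyl triflate | C[Si](C)(C)c1c(OCOC)cc(OCOC)cc1OS(=O)(=O)C(F)(F)F | intermediate
22 | 3,5-bis(methoxymethoxy)benzyne (not isolated) | COCOC1=CC(OCOC)=CC#C1 | intermediate
23 | ring-opened hydroxy aldehyde tautomer of 15, reacting as its cesium alkoxide (not isolated) | CC1=C2[C@H]([C@H]3[C@@H](CC1)C3(C)C)[C@](C)(C[C@H]2O)C=O | intermediate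
24 | ring B benzylic alcohol: arene between the C2 oxygen and C7', 7'-OH syn to the C4 methyl, two MOM ethers | CC1=C2[C@H]([C@H]3[C@@H](CC1)C3(C)C)[C@]1(C)C[C@H]2Oc2cc(OCOC)cc(OCOC)c2[C@H]1O | intermediate
25 | methallyltrimethylsilane | C=C(C)C[Si](C)(C)C | starting material
26 | 7'-methallyl compound: 2-methylallyl on C7' syn to the C4 methyl | CC1=C2[C@H]([C@H]3[C@@H](CC1)C3(C)C)[C@]1(C)C[C@H]2Oc2cc(OCOC)cc(OCOC)c2[C@H]1CC(C)=C | intermediate
27 | 7'-isobutyl bis-MOM ether | CC1=C2[C@H]([C@H]3[C@@H](CC1)C3(C)C)[C@]1(C)C[C@H]2Oc2cc(OCOC)cc(OCOC)c2[C@H]1CC(C)C | intermediate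
28 | 7'-isobutyl diphenol | CC1=C2[C@H]([C@H]3[C@@H](CC1)C3(C)C)[C@]1(C)C[C@H]2Oc2cc(O)cc(O)c2[C@H]1CC(C)C | intermediate
29 | bis-iminium salt of 28, drawn as the dichloride (not isolated) | CC1=C2[C@H]([C@H]3[C@@H](CC1)C3(C)C)[C@]1(C)C[C@H]2Oc2c(C=[N+](C)C)c(O)c(C=[N+](C)C)c(O)c2[C@H]1CC(C)C.[Cl-].[Cl-] | intermediate
30 | CNP0388405.1 | CC1=C2[C@H]([C@H]3[C@@H](CC1)C3(C)C)[C@]1(C)C[C@H]2Oc2c(C=O)c(O)c(C=O)c(O)c2[C@H]1CC(C)C | target

Total step count: 20. Longest linear sequence: 17 steps (steps 1–12 and 16–20); the aryne precursor 21 is a three-step branch (steps 13–15).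

Steps most likely to fail

Step 16. The closed lactolate may be arylated at the hemiacetal oxygen instead of the C2 alkoxide. Alternatively, the aryl anion formed after the desired O-arylation may be protonated before it closes the seven-membered ring, so that only an aryl ether forms. The fallback uses known reactions, sets out from 15 and returns at 24. Commercial 5-bromoresorcinol is protected with MOMCl and i-Pr2NEt to give 1-bromo-3,5-bis(methoxymethoxy)benzene F1. N-Iodosuccinimide iodinates F1 next to bromine to give 1-bromo-2-iodo-3,5-bis(methoxymethoxy)benzene F2. Iodine–magnesium exchange (i-PrMgCl·LiCl, THF, −40 °C) gives the ortho-bromoaryl Grignard reagent. This adds to the aldehyde tautomer of 15, deprotonated beforehand with one equivalent of i-PrMgCl, to give the bromoaryl diol F3 (either C7' epimer). Intramolecular C–O cross-coupling of the C2 hydroxyl with the aryl bromide (Pd(OAc)2, 2-(di-tert-butylphosphino)-1,1'-binaphthyl, Cs2CO3, toluene, 70 °C) then closes ring B with retention at C2 and gives 24. The benzylic hydroxyl cannot reach the bromide.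

Step 7. Ring closure through the five-atom tether may be slower than three competing processes: polymerisation of the terminal ynone, the homo-1,5-hydrogen shift that opens cis-alkyl vinylcyclopropanes on heating, and air dehydrogenation of the doubly allylic cyclohexa-1,4-diene to an arene. The fallback sets out from 9 and returns at 10. PhSO2Na in AcOH/EtOH adds to the ynone to give the β-sulfonyl enone F4 (drawn as the E isomer). Its doubly activated alkene serves as an alkyne equivalent and should cyclise well below the temperature of step 7 to the sulfonyl ketone F5; the configurations at C1 and C2 are immaterial. DBU then expels benzenesulfinate by an E1cB elimination and gives dienone 10.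

Step 12. The allyl cation may lose a proton to ring D trienes, or be trapped by external water on either face, faster than the hydrate closes the strained 2-oxabicyclo[2.2.1]heptane. The fallback sets out from 12 and returns at 15. Pinnick oxidation (NaClO2, NaH2PO4, 2-methyl-2-butene) gives the keto acid F6. Excess MeLi with CeCl3 adds to the enone carbonyl to give the hydroxy acid F7. Anhydrous acid (CSA, CH2Cl2) ionises the allylic alcohol, and the carboxyl group captures C2 irreversibly while proton loss stays reversible, giving the bridged lactone F8. i-Bu2AlH at −78 °C reduces F8 to lactol 15.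

Further compounds
F1 | step 16 | 1-bromo-3,5-bis(methoxymethoxy)benzene | COCOc1cc(Br)cc(OCOC)c1
F2 | step 16 | 1-bromo-2-iodo-3,5-bis(methoxymethoxy)benzene | COCOc1cc(OCOC)c(I)c(Br)c1
F3 | step 16 | bromoaryl diol: ring-opened 15 with 2-bromo-4,6-bis(methoxymethoxy)phenyl on the C7' carbinol (C7' configuration open) | CC1=C2[C@H]([C@H]3[C@@H](CC1)C3(C)C)[C@](C)(C[C@H]2O)C(O)c1c(Br)cc(OCOC)cc1OCOC
F4 | step 7 | (E)-β-(phenylsulfonyl) enone from 9 | C=C/C(C)=C/[C@H]1[C@@H](CCC(=O)/C=C/S(=O)(=O)c2ccccc2)C1(C)C
F5 | step 7 | sulfonyl ketone: cycloadduct with 1-H and 2-SO2Ph (C1 and C2 configurations open) | O=C1C2C(S(=O)(=O)c3ccccc3)CC=C(C)[C@H]2[C@H]2[C@@H](CC1)C2(C)C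
F6 | step 12 | keto acid: 12 with CO2H in place of CHO | O=C1C2=CC[C@](C)(C(=O)O)[C@H]2[C@H]2[C@@H](CC1)C2(C)C
F7 | step 12 | hydroxy acid: C10(OH)CH3 adduct of the keto acid (C10 configuration open) | CC1(O)C2=CC[C@](C)(C(=O)O)[C@H]2[C@H]2[C@@H](CC1)C2(C)C
F8 | step 12 | bridged lactone: 15 with C7' as the lactone carbonyl | CC1=C2[C@H]([C@H]3[C@@H](CC1)C3(C)C)[C@]1(C)C[C@H]2OC1=O
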